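Ring A (C12, C13, C14, C15, C8, C7) is opened at C13–C14 and C7–C8. In the ring B dienone precursor, the C13 aldehyde and the enone β-carbon C7 both flank quaternary C12. They form a 1,3-dielectrophile that a three-carbon bis-allylsilane (C14–C15(C16)–C8) can bridge. One operation forms both bonds, closes ring A cis-fused, sets C7 and C13 and leaves a C15 methylidene. The precursor is an (S)-4-formyl-4-(3-chloropropyl)cyclopentenone with an (E)-alkylidene chain ending in a nosylamide. Afterwards a C13 carbamate delivers oxygen to C15, and N-alkylation at C9 closes the azonine (ring C).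

Key step: step 12

Remark on the chemistry: atom labels C1–C16 follow the fawcettimine-type numbering of the target (C12 quaternary, C13 and C15 oxygenated, C5 ketone, C3=C4 alkene, N between C1 and C9, C16 methyl); the pseudoenantiomer of the cinchona phase-transfer catalyst that gives (S)-3 is assumed to be picked in a test alkylation.

Step 1
Reactants: 1 methyl 2-oxocyclopentane-1-carboxylate; 2 1-bromo-3-chloropropane
Product: 3 methyl (1S)-1-(3-chloropropyl)-2-oxocyclopentane-1-carboxylate
Conditions: N-(9-anthracenylmethyl)cinchonidinium or -cinchoninium chloride (10 mol%, using the pseudoenantiomer that gives (S)-3), K2CO3 (powder), toluene, 0 °C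
Reagents that add atoms: none
Why: Enantioselective phase-transfer C-alkylation of the β-keto ester: the enolate reacts as a tight ion pair with the chiral ammonium cation, which screens one face, and only the bromide end of 2 is displaced, so quaternary C12 should form with the S configuration.

Step 2
Reactants: 3 methyl (1S)-1-(3-chloropropyl)-2-oxocyclopentane-1-carboxylate
Product: 4 methyl (1S)-1-(3-chloropropyl)-2-(trifluoromethanesulfonyloxy)cyclopent-2-ene-1-carboxylate
Conditions: KHMDS, THF, −78 °C; PhNTf2, −78 → 0 °C
Reagents that add atoms: N-phenylbis(trifluoromethanesulfonimide), O=S(=O)(N(c1ccccc1)S(=O)(=O)C(F)(F)F)C(F)(F)F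
Why: Enol triflate formation: the ketone can enolise only toward its CH2 group because C12 carries no hydrogen, and the potassium enolate is O-sulfonylated at low temperature before it can attack the chloride.

Step 3
Reactants: 4 methyl (1S)-1-(3-chloropropyl)-2-(trifluoromethanesulfonyloxy)cyclopent-2-ene-1-carboxylate
Product: 5 methyl (1S)-1-(3-chloropropyl)cyclopent-2-ene-1-carboxylate
Conditions: Pd(OAc)2 (5 mol%), PPh3, HCO2H, Bu3N, DMF, 60 °C
Reagents that add atoms: none
Why: Palladium-catalysed formate reduction of a vinyl triflate: oxidative addition of zerovalent palladium, formate exchange, loss of CO2 and reductive elimination replace OTf by H, while ester, primary chloride and C12 are untouched.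

Step 4
Reactants: 5 methyl (1S)-1-(3-chloropropyl)cyclopent-2-ene-1-carboxylate
Product: 6 methyl (1R)-1-(3-chloropropyl)-4-oxocyclopent-2-ene-1-carboxylate
Conditions: CrO3, 3,5-dimethylpyrazole, CH2Cl2, −20 °C
Reagents that add atoms: chromium trioxide, O=[Cr](=O)=O
Why: Allylic oxidation with the CrO3–3,5-dimethylpyrazole complex: the only allylic hydrogens sit on the CH2 remote from quaternary C12, so the carbonyl (C5) should appear 1,3 to C12 with the alkene (C6=C7) left in place, giving the 4,4-disubstituted cyclopentenone without a separate carbonyl transposition (the descriptor becomes R only through the priority rules).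

Step 5
Reactants: 7 3-aminopropan-1-ol
Product: 8 N-(3-hydroxypropyl)-2-nitrobenzenesulfonamide
Conditions: 2-nitrobenzenesulfonyl chloride (1.0 equiv), Et3N, CH2Cl2, 0 °C
Reagents that add atoms: 2-nitrobenzenesulfonyl chloride, O=S(=O)(Cl)c1ccccc1[N+](=O)[O-]
Why: Sulfonamide formation: the amine is sulfonylated far faster than the alcohol, so one equivalent of sulfonyl chloride should react at nitrogen only.

Step 6
Reactants: 8 N-(3-hydroxypropyl)-2-nitrobenzenesulfonamide
Product: 9 N-(3-oxopropyl)-2-nitrobenzenesulfonamide
Conditions: Dess–Martin periodinane, NaHCO3, CH2Cl2, 0 °C → rt; used crude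
Reagents that add atoms: none
Why: Dess–Martin oxidation of the primary alcohol under buffered, non-basic conditions, which avoids β-elimination of the sulfonamide from the aldehyde.

Step 7
Reactants: 6 methyl (1R)-1-(3-chloropropyl)-4-oxocyclopent-2-ene-1-carboxylate; 9 N-(3-oxopropyl)-2-nitrobenzenesulfonamide
Product: 11 methyl (1S)-1-(3-chloropropyl)-5-[1-hydroxy-3-(2-nitrobenzenesulfonamido)propyl]-4-oxocyclopent-2-ene-1-carboxylate (aldol adduct; mixture at the two new centres), via silyl dienol ether 10 (not isolated)
Conditions: TMSOTf, Et3N, CH2Cl2, 0 °C; volatiles removed; then 9, BF3·OEt2, CH2Cl2, −78 °C; aq. NaHCO3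
Reagents that add atoms: none
Why: Mukaiyama aldol addition: soft enolisation can occur only at C4 and avoids a free enolate, which the acidic N–H of 9 would quench and the chloride could alkylate, and the BF3-activated aldehyde then adds to C4; both new stereocentres disappear in step 8.

Step 8
Reactants: 11 methyl (1S)-1-(3-chloropropyl)-5-[1-hydroxy-3-(2-nitrobenzenesulfonamido)propyl]-4-oxocyclopent-2-ene-1-carboxylate
Product: 13 methyl (1S,5E)-1-(3-chloropropyl)-5-[3-(2-nitrobenzenesulfonamido)propylidene]-4-oxocyclopent-2-ene-1-carboxylate, via mesylate 12 (not isolated)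
Conditions: MsCl (1.2 equiv), Et3N, CH2Cl2, −10 °C; then DBU, rt
Reagents that add atoms: none
Why: Mesylation of the aldol hydroxyl followed by E1cB elimination should give the conjugated alkylidene as its more stable E isomer (chain anti to the C5 carbonyl and therefore cis to C12, as ring C will need), and under DBU the sulfonamide is present as its anion, so it cannot leave by vinylogous β-elimination.

Step 9
Reactants: 13 methyl (1S,5E)-1-(3-chloropropyl)-5-[3-(2-nitrobenzenesulfonamido)propylidene]-4-oxocyclopent-2-ene-1-carboxylate
Product: 14 (4S,5E)-4-(3-chloropropyl)-4-(hydroxymethyl)-5-[3-(2-nitrobenzenesulfonamido)propylidene]cyclopent-2-en-1-ol (C1 epimers)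
Conditions: DIBAL-H (i-Bu2AlH), CH2Cl2, −78 → −40 °C; aq. potassium sodium tartrate
Reagents that add atoms: none
Why: Hydride reduction with DIBAL-H at low temperature takes the ester to the primary alcohol and the cross-conjugated ketone to the allylic alcohol by 1,2-addition, which postpones the sensitive C13 aldehyde to the last step before the annulation; the sulfonamide is masked as its N-aluminium salt, and nitroarene and chloride are tolerated at this temperature.

Step 10
Reactants: 14 (4S,5E)-4-(3-chloropropyl)-4-(hydroxymethyl)-5-[3-(2-nitrobenzenesulfonamido)propylidene]cyclopent-2-en-1-ol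
Product: 15 (1S,5E)-1-(3-chloropropyl)-5-[3-(2-nitrobenzenesulfonamido)propylidene]-4-oxocyclopent-2-ene-1-carbaldehyde
Conditions: Dess–Martin periodinane, NaHCO3, CH2Cl2, 0 °C → rt
Reagents that add atoms: none
Why: Dess–Martin oxidation of both hydroxyls in one operation returns the dienone and unveils the non-enolisable C13 aldehyde under buffered conditions that avoid deformylation.

Step 11
Reactants: 16 3-chloro-2-(chloromethyl)prop-1-ene
Product: 17 2-methylidene-1,3-bis(trimethylsilyl)propane
Conditions: Mg, TMSCl, THF, reflux
Reagents that add atoms: chlorotrimethylsilane, C[Si](C)(C)Cl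
Why: Barbier-type in situ Grignard formation at each allylic chloride with immediate trapping by TMSCl should give the bis-allylsilane.

Step 12
Reactants: 15 (1S,5E)-1-(3-chloropropyl)-5-[3-(2-nitrobenzenesulfonamido)propylidene]-4-oxocyclopent-2-ene-1-carbaldehyde; 17 2-methylidene-1,3-bis(trimethylsilyl)propane
Product: 19 (1E,3aS,7S,7aS)-7a-(3-chloropropyl)-7-hydroxy-5-methylidene-1-[3-(2-nitrobenzenesulfonamido)propylidene]octahydro-2H-inden-2-one, via hydroxy allylsilane 18 (not isolated)
Conditions: 17 (1.2 equiv), BF3·OEt2, CH2Cl2 (0.01 M), −78 °C; then TiCl4, −78 → −40 °C; aq. NaHCO3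
Reagents that add atoms: none
Why: The BF3-activated C13 aldehyde is attacked by the methylidene carbon of 17 in an SE2' Hosomi–Sakurai allylation (C13–C14) that expels one silyl group and leaves a new allylsilane 18 tethered through C13; TiCl4 then activates the C5 enone, the allylsilane terminus adds to C7 (C7–C8), and loss of the second silyl group unveils the C15 methylidene. Both stages are known reaction types, namely aldehyde allylation with this bis-allylsilane and Lewis acid-promoted intramolecular conjugate addition of an allylsilane to an enone. Ring A closes in a 6-exo-trig mode onto C7, whereas attack at C3 would require a seven-membered ring. C7 is fixed by the tether from C12, which can reach only the face of ring B that carries C13, so the fusion is cis; C13 is set in the first addition, where allylic strain from the C2 methylene should turn the aldehyde hydrogen toward the alkylidene and the nucleophile should add anti to the C4 vinyl carbon (Felkin–Anh), placing O13 on the side of C4 (13S). The step needs the aldehyde to react before either enone, which is secured by using BF3·OEt2 (it promotes aldehyde allylation but not conjugate allylation) before TiCl4 is added, and it needs one-to-one coupling rather than addition to a second aldehyde, which high dilution secures.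

Step 13
Reactants: 19 (1E,3aS,7S,7aS)-7a-(3-chloropropyl)-7-hydroxy-5-methylidene-1-[3-(2-nitrobenzenesulfonamido)propylidene]octahydro-2H-inden-2-one
Product: 21 (1E,3aS,7S,7aS)-7a-(3-chloropropyl)-5-methylidene-1-[3-(2-nitrobenzenesulfonamido)propylidene]-2-oxooctahydro-1H-inden-7-yl carbamate, via N-trichloroacetyl carbamate 20 (not isolated)
Conditions: Cl3CC(O)NCO, CH2Cl2, 0 °C; then K2CO3, MeOH, 0 °C
Reagents that add atoms: trichloroacetyl isocyanate, O=C=NC(=O)C(Cl)(Cl)Cl
Why: O-Carbamoylation with the highly electrophilic acyl isocyanate should be complete within minutes at the hindered C13 hydroxyl under neutral conditions, where the weakly nucleophilic sulfonamide N–H does not compete (a base-mediated carbonate formation would acylate it first), and mild methanolysis removes the trichloroacetyl group; the carbamate masks O13 during ring closure and later delivers oxygen to C15.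

Step 14
Reactants: 21 (1E,3aS,7S,7aS)-7a-(3-chloropropyl)-5-methylidene-1-[3-(2-nitrobenzenesulfonamido)propylidene]-2-oxooctahydro-1H-inden-7-yl carbamate
Product: 23 tricyclic N-nosyl azonine carbamate (21 with N bonded to C9 in place of chlorine; ring C = C4=C3–C2–C1–N–C9–C10–C11–C12; 3E,7S,12S,13S), via primary iodide 22 (not isolated)
Conditions: Cs2CO3, NaI (cat.), MeCN (0.005 M), 70 °C
Reagents that add atoms: none
Why: Intramolecular Fukuyama N-alkylation: the caesium nosylamide displaces the primary halide (chloride after in situ Finkelstein exchange to iodide), the E alkene holds the C1 chain on the C12 side and high dilution suppresses oligomers, so the nine-membered ring C should close; with O13 carbamoylated no tetrahydropyran can form.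

Step 15
Reactants: 23 tricyclic N-nosyl azonine carbamate
Product: 24 tricyclic secondary amine carbamate (23 without the sulfonyl group; 3E,7S,12S,13S)
Conditions: PhSH, K2CO3, MeCN, rt
Reagents that add atoms: none
Why: Fukuyama denosylation: thiolate adds ipso to the nitroarene (Meisenheimer adduct) and the sulfonamide collapses with loss of SO2 to the secondary amine; carbamate and exocyclic alkene are inert, and a small excess of thiol limits reversible conjugate addition to the enone.

Step 16
Reactants: 24 tricyclic secondary amine carbamate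
Product: 25 tricyclic N-formyl carbamate (3E,7S,12S,13S)
Conditions: acetic formic anhydride, pyridine, CH2Cl2, 0 °C
Reagents that add atoms: acetic formic anhydride, CC(=O)OC=O
Why: N-Formylation of the secondary amine with the mixed anhydride, which transfers the formyl group selectively; the carbamate NH2 is not nucleophilic enough to react.

Step 17
Reactants: 25 tricyclic N-formyl carbamate
Product: 27 cyclic 13,15-carbonate with a C15 iodomethyl group (3E,7S,12S,13S,15S), via cyclic iminocarbonate 26 (not isolated)
Conditions: I2, NaHCO3, Et2O/H2O, 0 °C → rt; aq. Na2S2O3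
Reagents that add atoms: iodine, II; water, O
Why: Carbamate-mediated iodocyclisation: the iodonium ion of the electron-rich exocyclic alkene is opened at tertiary C15 by the carbamate carbonyl oxygen (6-exo, Markovnikov) and the iminocarbonate is hydrolysed in the aqueous phase to the cyclic carbonate, so the new C15–O bond, delivered from O13 across ring A, is necessarily cis to C13–O (15S).

Step 18
Reactants: 27 cyclic 13,15-carbonate with a C15 iodomethyl group
Product: 28 cyclic 13,15-carbonate with a C15 methyl group (3E,7S,12S,13S,15S)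
Conditions: Bu3SnH, AIBN, PhMe, 80 °C
Reagents that add atoms: none
Why: Radical chain dehalogenation with Bu3SnH: iodine abstraction from the primary iodide is far faster than any reaction of the stannyl radical with enone, formamide or carbonate, and the nitroarene that would inhibit the chain has already been removed.

Step 19
Reactants: 28 cyclic 13,15-carbonate with a C15 methyl group
Product: 29 13,15-diol (3E,7S,12S,13S,15S)
Conditions: K2CO3, MeOH, 0 °C → rt
Reagents that add atoms: none
Why: Base-catalysed methanolysis (transesterification) of the bridged cyclic carbonate should release the cis-1,3-diol without touching the tertiary formamide or any stereocentre.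

Step 20
Reactants: 29 13,15-diol
Product: 30 CNP0137427.1 (13,15-diacetate; 3E,7S,12S,13S,15S)
Conditions: Ac2O, DMAP, Et3N, CH2Cl2, rt → 40 °C
Reagents that add atoms: acetic anhydride, CC(=O)OC(C)=O
Why: DMAP-catalysed acylation esterifies the secondary C13 hydroxyl and, on gentle warming, the tertiary C15 hydroxyl, giving the diacetate target.

Compound list

1 | methyl 2-oxocyclopentane-1-carboxylate | COC(=O)C1CCCC1=O | starting material
2 | 1-bromo-3-chloropropane | ClCCCBr | starting material
3 | methyl (1S)-1-(3-chloropropyl)-2-oxocyclopentane-1-carboxylate | COC(=O)[C@]1(CCCCl)CCCC1=O | intermediate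
4 | methyl (1S)-1-(3-chloropropyl)-2-(trifluoromethanesulfonyloxy)cyclopent-2-ene-1-carboxylate | COC(=O)[C@]1(CCCCl)CCC=C1OS(=O)(=O)C(F)(F)F | intermediate
5 | methyl (1S)-1-(3-chloropropyl)cyclopent-2-ene-1-carboxylate | COC(=O)[C@]1(CCCCl)CCC=C1 | intermediate
6 | methyl (1R)-1-(3-chloropropyl)-4-oxocyclopent-2-ene-1-carboxylate | COC(=O)[C@]1(CCCCl)CC(=O)C=C1 | intermediate
7 | 3-aminopropan-1-ol | NCCCO | starting material
8 | N-(3-hydroxypropyl)-2-nitrobenzenesulfonamide | OCCCNS(=O)(=O)c1ccccc1[N+](=O)[O-] | intermediate
9 | N-(3-oxopropyl)-2-nitrobenzenesulfonamide | O=CCCNS(=O)(=O)c1ccccc1[N+](=O)[O-] | intermediate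
10 | methyl (1S)-1-(3-chloropropyl)-3-(trimethylsilyloxy)cyclopenta-2,4-diene-1-carboxylate (silyl dienol ether, not isolated) | COC(=O)[C@]1(CCCCl)C=C(O[Si](C)(C)C)C=C1 | intermediate
11 | methyl (1S)-1-(3-chloropropyl)-5-[1-hydroxy-3-(2-nitrobenzenesulfonamido)propyl]-4-oxocyclopent-2-ene-1-carboxylate (mixture at the two new centres) | COC(=O)[C@@]1(CCCCl)C=CC(=O)C1C(O)CCNS(=O)(=O)c1ccccc1[N+](=O)[O-] | intermediate
12 | methanesulfonate of 11 (not isolated) | COC(=O)[C@@]1(CCCCl)C=CC(=O)C1C(OS(C)(=O)=O)CCNS(=O)(=O)c1ccccc1[N+](=O)[O-] | intermediate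
13 | methyl (1S,5E)-1-(3-chloropropyl)-5-[3-(2-nitrobenzenesulfonamido)propylidene]-4-oxocyclopent-2-ene-1-carboxylate | COC(=O)[C@@]1(CCCCl)C=CC(=O)/C1=C/CCNS(=O)(=O)c1ccccc1[N+](=O)[O-] | intermediate
14 | (4S,5E)-4-(3-chloropropyl)-4-(hydroxymethyl)-5-[3-(2-nitrobenzenesulfonamido)propylidene]cyclopent-2-en-1-ol (C1 epimers) | OC[C@@]1(CCCCl)C=CC(O)/C1=C/CCNS(=O)(=O)c1ccccc1[N+](=O)[O-] | intermediate
15 | (1S,5E)-1-(3-chloropropyl)-5-[3-(2-nitrobenzenesulfonamido)propylidene]-4-oxocyclopent-2-ene-1-carbaldehyde (annulation precursor) | O=C[C@@]1(CCCCl)C=CC(=O)/C1=C/CCNS(=O)(=O)c2ccccc2[N+](=O)[O-] | intermediate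
16 | 3-chloro-2-(chloromethyl)prop-1-ene | C=C(CCl)CCl | starting material
17 | 2-methylidene-1,3-bis(trimethylsilyl)propane | C=C(C[Si](C)(C)C)C[Si](C)(C)C | intermediate
18 | C13 homoallylic alcohol of 15 carrying the 2-(trimethylsilylmethyl)allyl group (13S; not isolated) | O[C@@H](CC(=C)C[Si](C)(C)C)[C@@]1(CCCCl)C=CC(=O)/C1=C/CCNS(=O)(=O)c1ccccc1[N+](=O)[O-] | intermediate
19 | (1E,3aS,7S,7aS)-7a-(3-chloropropyl)-7-hydroxy-5-methylidene-1-[3-(2-nitrobenzenesulfonamido)propylidene]octahydro-2H-inden-2-one (annulation product) | O[C@H]1CC(=C)C[C@H]2CC(=O)/C(=C/CCNS(=O)(=O)c3ccccc3[N+](=O)[O-])[C@]21CCCCl | intermediate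
20 | N-trichloroacetyl carbamate of 19 (not isolated) | O=C(NC(=O)C(Cl)(Cl)Cl)O[C@H]1CC(=C)C[C@H]2CC(=O)/C(=C/CCNS(=O)(=O)c3ccccc3[N+](=O)[O-])[C@]21CCCCl | intermediate
21 | (1E,3aS,7S,7aS)-7a-(3-chloropropyl)-5-methylidene-1-[3-(2-nitrobenzenesulfonamido)propylidene]-2-oxooctahydro-1H-inden-7-yl carbamate | NC(=O)O[C@H]1CC(=C)C[C@H]2CC(=O)/C(=C/CCNS(=O)(=O)c3ccccc3[N+](=O)[O-])[C@]21CCCCl | intermediate
22 | C9 iodide corresponding to 21 (not isolated) | NC(=O)O[C@H]1CC(=C)C[C@H]2CC(=O)/C(=C/CCNS(=O)(=O)c3ccccc3[N+](=O)[O-])[C@]21CCCI | intermediate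
23 | tricyclic N-(2-nitrobenzenesulfonyl) azonine 13-carbamate (3E,7S,12S,13S) | NC(=O)O[C@H]1CC(=C)C[C@H]2CC(=O)/C3=C/CCN(S(=O)(=O)c4ccccc4[N+](=O)[O-])CCC[C@@]321 | intermediate
24 | tricyclic secondary amine 13-carbamate (3E,7S,12S,13S) | NC(=O)O[C@H]1CC(=C)C[C@H]2CC(=O)/C3=C/CCNCCC[C@@]321 | intermediate
25 | tricyclic N-formyl 13-carbamate (3E,7S,12S,13S) | NC(=O)O[C@H]1CC(=C)C[C@H]2CC(=O)/C3=C/CCN(C=O)CCC[C@@]321 | intermediate
26 | cyclic 13,15-iminocarbonate with C15 iodomethyl (not isolated; 15S) | N=C4O[C@H]1C[C@@](CI)(O4)C[C@H]2CC(=O)/C3=C/CCN(C=O)CCC[C@@]321 | intermediate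
27 | cyclic 13,15-carbonate with C15 iodomethyl (3E,7S,12S,13S,15S) | O=C4O[C@H]1C[C@@](CI)(O4)C[C@H]2CC(=O)/C3=C/CCN(C=O)CCC[C@@]321 | intermediate
28 | cyclic 13,15-carbonate with C15 methyl (3E,7S,12S,13S,15S) | O=C4O[C@H]1C[C@@](C)(O4)C[C@H]2CC(=O)/C3=C/CCN(C=O)CCC[C@@]321 | intermediate
29 | N-formyl 13,15-diol (3E,7S,12S,13S,15S) | O[C@H]1C[C@@](C)(O)C[C@H]2CC(=O)/C3=C/CCN(C=O)CCC[C@@]321 | intermediate
30 | CNP0137427.1 (13,15-diacetate; 3E,7S,12S,13S,15S) | CC(=O)O[C@H]1C[C@@](C)(OC(C)=O)C[C@H]2CC(=O)/C3=C/CCN(C=O)CCC[C@@]321 | target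

Total step count: 20 (17 on the main line, 2 for aldehyde 9, 1 for bis-allylsilane 17).
Longest linear sequence: 17 steps (steps 1–4, 7–10, 12–20).

Steps most likely to fail

Step 12. Facial selectivity in the first, intermolecular allylation may be poor, so that the C13 epimer forms alongside 19. The fallback sets out from 15: the annulation is run as in step 12 without regard to this selectivity, and the mixture of 19 and its 13-epimer F1 is oxidised (Dess–Martin periodinane, NaHCO3, CH2Cl2) to the single C13 ketone F2. F2 is then reduced with NaBH4 in CH2Cl2/MeOH at −78 °C. The saturated C13 ketone should react before the conjugated C5 enone, and hydride should arrive from the convex face, anti to ring B. This returns to the route at 19, with C13 set by substrate-controlled reduction instead of by the allylation.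

Step 17. Capture of the iodonium ion by the carbamate may stall, because ring A has to place C13–O axial and syn to C6 while ring C is already in place. The fallback sets out from 21: the same carbamate iodocyclisation (I2, NaHCO3, Et2O/H2O) is run on the conformationally freer bicycle and should give iodocarbonate F3. Ring C is then closed (Cs2CO3, NaI, MeCN, high dilution) to N-nosyl azonine iodocarbonate F4; the neopentyl-type iodomethyl group should not be displaced. The nosyl group is removed with short exposure to PhSH/K2CO3 to give amine iodocarbonate F5, and immediate N-formylation with acetic formic anhydride rejoins the route at 27.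

Step 1. Enantioselectivity may be low in the phase-transfer alkylation with an unactivated alkyl bromide. The fallback sets out from 1: conjugate addition to acrolein catalysed by a 6'-hydroxy cinchona base (9-O-benzylcupreidine or its cupreine pseudoenantiomer, CH2Cl2, −20 °C) should give aldehyde F6. Chemoselective reduction of the aldehyde (NaBH4, EtOH, −78 °C) gives alcohol F7, and Appel chlorination (PPh3, CCl4) returns to the route at 3.

Further compounds

F1 | step 12 | 13-epimer of 19 (3aS,7R,7aS) | O[C@@H]1CC(=C)C[C@H]2CC(=O)/C(=C/CCNS(=O)(=O)c3ccccc3[N+](=O)[O-])[C@]21CCCCl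
F2 | step 12 | C13 ketone derived from 19 and F1 | O=C1CC(=C)C[C@H]2CC(=O)/C(=C/CCNS(=O)(=O)c3ccccc3[N+](=O)[O-])[C@]21CCCCl
F3 | step 17 | cyclic 13,15-carbonate with C15 iodomethyl, open-chain nosylamide and C9 chloride | O=C3O[C@H]1C[C@@](CI)(O3)C[C@H]2CC(=O)/C(=C/CCNS(=O)(=O)c4ccccc4[N+](=O)[O-])[C@]21CCCCl
F4 | step 17 | N-nosyl azonine iodocarbonate | O=C4O[C@H]1C[C@@](CI)(O4)C[C@H]2CC(=O)/C3=C/CCN(S(=O)(=O)c5ccccc5[N+](=O)[O-])CCC[C@@]321
F5 | step 17 | secondary amine iodocarbonate | O=C4O[C@H]1C[C@@](CI)(O4)C[C@H]2CC(=O)/C3=C/CCNCCC[C@@]321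
F6 | step 1 | methyl (1S)-2-oxo-1-(3-oxopropyl)cyclopentane-1-carboxylate | COC(=O)[C@]1(CCC=O)CCCC1=O
F7 | step 1 | methyl (1S)-1-(3-hydroxypropyl)-2-oxocyclopentane-1-carboxylate | COC(=O)[C@]1(CCCO)CCCC1=O
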